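- Late in the earlier runs, at 4.00 h, I compared the two capture products through the selectivity factor S, target over other capture product: alder read 0.600 and maple read 1.76.

| setting | alder | maple | birch | flask |
|---|---|---|---|---|
| substrate | 0.010 M | 0.040 M | 0.020 M | 0.020 M |
| first nucleophile | 1 equiv | 1 equiv | 1 equiv | 1.00 equiv |
| second nucleophile | 0.50 equiv | 0.50 equiv | 0.75 equiv | 0.500 equiv |
| remark | run made earlier | run made earlier | run made earlier |  |
| time |  |  |  | 5.0 h |

- alder (time / h: other capture product / %, target / %, substrate / %): 0.250: 7, 0, 90; 0.833: 16, 4, 67; 1.33: 22, 4, 50; 2.00: 22, 10, 37; 3.00: 27, 11, 24; 4.00: 25, 15, 13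
- maple (time / h: other capture product / %, target / %, substrate / %): 0.250: 7, 2, 90; 0.833: 12, 9, 65; 1.33: 16, 11, 48; 2.00: 17, 18, 33; 3.00: 19, 27, 21; 4.00: 17, 30, 13
- birch (time / h: other capture product / %, target / %, substrate / %): 0.333: 11, 0, 88; 1.00: 20, 6, 61; 2.00: 20, 13, 36; 3.00: 21, 20, 22; 4.00: 24, 23, 15

(each reading ± 1.5 percentage points)

- the earlier runs were read with a standard deviation of 1.5 percentage points

- share of other capture product in other capture product plus target at 2.0 min
- share of other capture product in other capture product plus target at 5.0 h

- My bench rule was that dilution at fixed equivalents leaves S unchanged, since two nucleophiles competing for one species keep their concentration ratio, here 2.00 in both alder and maple.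
- That rule stopped working between these two runs: a charge ratio of 4.00 raised S by a factor of 2.93, so S did depend on concentration.
- I therefore carried the apparent order of S in substrate concentration, the logarithm of the S ratio over the logarithm of the charge ratio: n = 0.778, a reading from values scattered by 1.5 points.
- Scaling alder by n, I reckoned S = 1.03 for the flask at 4.00 h, a share of other capture product of 49.3%; that figure is my own and belongs to that earlier time, not to 5.0 h.
- The forecast gave 95% (range 82% to 100%) at 2.0 min and 46% (range 39% to 53%) at 5.0 h, noting that “Target is favoured by higher concentration”.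
- The flask gave 89.9% at 2.0 min, lower than the forecast's 95%, and 46.7% at 5.0 h, against 46%. In the flask, target and other capture product stood level at 3.64 h, at 21.5% each. The flask's share at 5.0 h means S = 1.14, and this value replaced alder as my base for scaling with n.

    substrate → intermediate (k = 1.24 × 10⁻⁴ s⁻¹)
    second nucleophile + intermediate → other capture product (k = 5.09 L mol⁻¹ s⁻¹)
    2 second nucleophile → self-condensation product (k = 0.0501 L mol⁻¹ s⁻¹)
    substrate + intermediate → side product (k = 0.204 L mol⁻¹ s⁻¹)
    first nucleophile + intermediate → target (k = 0.267 L mol⁻¹ s⁻¹)
    intermediate → solvolysis product (k = 0.00498 s⁻¹)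

- For the neighbour flask with 0.0050 M of substrate at the same equivalents, n turned that S into 0.389, a share of 72.0% at 5.0 h; the computed share for that neighbour flask is 72.2%.

The readings were computed on assumed constants; the scatter is artificial.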